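**Retrosynthetic overview**
1. Target 17 consists of two (3R,4S)-4-oxy-7-methoxy-3-methylisochroman-1-one halves joined by an ether from C4 of the upper half to O6′ of the lower half; the last operation removes three phenolic MOM groups and the 4′-O-TBS group from 16.
2. Key disconnection, both δ-lactone rings at once: the aryl–benzylic bonds C4a–C4 and C4a′–C4′. Enabling feature: in each half C4 is an oxygen-bearing sp3 carbon held five atoms (C8a, C1, O2, C3) from the aryl carbon C4a by the lactone ester, so an α-oxy radical at C4 (from a carboxylic acid on C4) and a C4a–iodine bond can be joined on nickel; this leads back to the acyclic diacid 14.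
3. The C4–O–C6′ ether is made before any ring, at a non-benzylic α-carbon, by Mitsunobu reaction of α-hydroxy ester 9 with the para-phenol of 11, a second copy of the same building block (TBS on O2, aryl MOM groups removed).
4. Building block 9: D-threonine supplies C3, its methyl group and C4 (C2 of the amino acid), and its carboxyl group is the traceless radical precursor. The C3 hydroxyl is esterified with inversion by iodo acid 5, made from 2-methoxyresorcinol by C–H borylation/iodination and ortho-lithiation/carboxylation.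
5. Ring order: both arenes are bought; the lower and the upper lactone ring are closed last, in the same operation (step 12).

Key step: step 12

Remark on the chemistry: isochroman-1-one numbering is used (unprimed = half whose C4 carries the aryl ether, primed = half with the free 4′-OH). The C2 configuration of the butanoate units is carried as drawn but is erased in step 12, so only C3 of D-threonine has to be correct.

**Route**

Step 1
Reactants: 1 2-methoxybenzene-1,3-diol (2-methoxyresorcinol)
Product: 2 2-methoxy-1,3-bis(methoxymethoxy)benzene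
Conditions: MOMCl, i-Pr2NEt, CH2Cl2, 0 °C to rt
Reagents that add atoms: chloromethyl methyl ether (MOMCl), COCCl
Why: Base-mediated O-alkylation of both phenols gives the bis-MOM acetal, which later acidifies and directs the ortho-lithiation and is removable with mild acid; no stereocentre is involved.

Step 2
Reactants: 2 2-methoxy-1,3-bis(methoxymethoxy)benzene
Product: 4 5-iodo-2-methoxy-1,3-bis(methoxymethoxy)benzene, via aryl pinacol boronate 3 (not isolated)
Conditions: [Ir(OMe)(cod)]2 (1.5 mol%), dtbpy, B2pin2, THF, 80 °C; then CuI (10 mol%), 1,10-phenanthroline, KI, MeOH/H2O, air, 80 °C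
Reagents that add atoms: bis(pinacolato)diboron, B1(OC(C)(C)C(C)(C)O1)B1OC(C)(C)C(C)(C)O1 (its boron is kept only in 3); potassium iodide, [K+].[I-]
Why: Sterically controlled iridium-catalysed C–H borylation should occur only at C5, the one C–H without an ortho substituent, and the copper-catalysed aerobic iododeboronation (non-acidic, so the MOM acetals survive) then places iodine meta to both oxygens, where electrophilic halogenation cannot.

Step 3
Reactants: 4 5-iodo-2-methoxy-1,3-bis(methoxymethoxy)benzene
Product: 5 6-iodo-3-methoxy-2,4-bis(methoxymethoxy)benzoic acid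
Conditions: LDA, THF, −78 °C; then CO2; then 1 M HCl to pH 3, 0 °C
Reagents that add atoms: carbon dioxide, O=C=O
Why: Directed ortho-metalation removes the proton flanked by iodine and OMOM (C4 and C6 are equivalent by symmetry), and carboxylation of the chelated aryllithium at −78 °C should outrun aryne formation.

Step 4
Reactants: 6 D-threonine
Product: 7 (2R,3S)-2,3-dihydroxybutanoic acid
Conditions: NaNO2, H2SO4 (aq), 0 °C to rt
Reagents that add atoms: water, O
Why: Nitrous acid deamination of the α-amino acid proceeds with net retention at C2 (double inversion through carboxylate participation) and leaves the C3 stereocentre untouched.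

Step 5
Reactants: 7 (2R,3S)-2,3-dihydroxybutanoic acid
Product: 8 methyl (2R,3S)-2,3-dihydroxybutanoate
Conditions: HCl (cat.), MeOH, 40 °C
Reagents that add atoms: methanol, CO
Why: Fischer esterification; no stereocentre is touched.

Step 6
Reactants: 8 methyl (2R,3S)-2,3-dihydroxybutanoate; 5 6-iodo-3-methoxy-2,4-bis(methoxymethoxy)benzoic acid
Product: 9 methyl (2R,3R)-2-hydroxy-3-{[6-iodo-3-methoxy-2,4-bis(methoxymethoxy)benzoyl]oxy}butanoate
Conditions: PPh3, DIAD, toluene, 0 °C to rt
Reagents that add atoms: none
Why: Mitsunobu esterification, the standard way to join a doubly ortho-substituted benzoic acid (as nucleophile) to a secondary alcohol; the oxyphosphonium ion should form at the β-hydroxyl because the α-hydroxyl is deactivated by the ester (the known regioselection for syn-2,3-dihydroxy esters), and SN2 inversion turns (3S) into the (3R) centre that becomes C3 and C3′ of the lactones.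

Step 7
Reactants: 9 methyl (2R,3R)-2-hydroxy-3-{[6-iodo-3-methoxy-2,4-bis(methoxymethoxy)benzoyl]oxy}butanoate
Product: 10 methyl (2R,3R)-2-[(tert-butyldimethylsilyl)oxy]-3-{[6-iodo-3-methoxy-2,4-bis(methoxymethoxy)benzoyl]oxy}butanoate
Conditions: TBSCl, imidazole, DMF, rt
Reagents that add atoms: tert-butyldimethylsilyl chloride, C[Si](C)(Cl)C(C)(C)C
Why: Silylation of the remaining α-hydroxyl masks the future 4′-oxygen; the hindered aroyl group should not migrate and the non-Lewis-acidic conditions leave the aryl MOM acetals intact.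

Step 8
Reactants: 10 methyl (2R,3R)-2-[(tert-butyldimethylsilyl)oxy]-3-{[6-iodo-3-methoxy-2,4-bis(methoxymethoxy)benzoyl]oxy}butanoate
Product: 11 methyl (2R,3R)-2-[(tert-butyldimethylsilyl)oxy]-3-[(2,4-dihydroxy-6-iodo-3-methoxybenzoyl)oxy]butanoate
Conditions: ZnBr2, n-PrSH, CH2Cl2, 0 °C to rt
Reagents that add atoms: none
Why: Lewis-acid/thiol cleavage of aryl MOM ethers (the thiol traps the methoxymethyl cation) is chemoselective in the presence of the silyl ether and the esters.

Step 9
Reactants: 11 methyl (2R,3R)-2-[(tert-butyldimethylsilyl)oxy]-3-[(2,4-dihydroxy-6-iodo-3-methoxybenzoyl)oxy]butanoate; 9 methyl (2R,3R)-2-hydroxy-3-{[6-iodo-3-methoxy-2,4-bis(methoxymethoxy)benzoyl]oxy}butanoate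
Product: 12 methyl (2S,3R)-2-[3-hydroxy-5-iodo-2-methoxy-4-({[(2R,3R)-3-[(tert-butyldimethylsilyl)oxy]-4-methoxy-4-oxobutan-2-yl]oxy}carbonyl)phenoxy]-3-{[6-iodo-3-methoxy-2,4-bis(methoxymethoxy)benzoyl]oxy}butanoate
Conditions: PPh3, DIAD, THF, 0 °C to rt
Reagents that add atoms: none
Why: Mitsunobu etherification of an α-hydroxy ester with a phenol; only the para-hydroxyl of 11 should react because the ortho-hydroxyl is hydrogen-bonded to the ester carbonyl, and the inversion at C2 is irrelevant because that centre is erased in step 12.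

Step 10
Reactants: 12 (ether-linked diester with free ortho-phenol)
Product: 13 methyl (2S,3R)-2-[5-iodo-2-methoxy-3-(methoxymethoxy)-4-({[(2R,3R)-3-[(tert-butyldimethylsilyl)oxy]-4-methoxy-4-oxobutan-2-yl]oxy}carbonyl)phenoxy]-3-{[6-iodo-3-methoxy-2,4-bis(methoxymethoxy)benzoyl]oxy}butanoate
Conditions: MOMCl, i-Pr2NEt, CH2Cl2, 0 to 40 °C
Reagents that add atoms: chloromethyl methyl ether (MOMCl), COCCl
Why: MOM protection of the chelated phenol removes the only oxidisable phenoxide before step 12; the amine base is too weak to enolise the α-aryloxy ester.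

Step 11
Reactants: 13 (fully protected dimethyl ester)
Product: 14 (2S,3R)-2-[4-({[(1R,2R)-1-carboxy-1-[(tert-butyldimethylsilyl)oxy]propan-2-yl]oxy}carbonyl)-5-iodo-2-methoxy-3-(methoxymethoxy)phenoxy]-3-{[6-iodo-3-methoxy-2,4-bis(methoxymethoxy)benzoyl]oxy}butanoic acid
Conditions: Me3SnOH, 1,2-dichloroethane, 80 °C; then cold 0.1 M HCl wash
Reagents that add atoms: trimethyltin hydroxide, C[Sn](C)(C)O (supplies the hydroxyl oxygen of each acid)
Why: Trimethyltin hydroxide cleaves the two methyl esters by a mild, nearly neutral acyl–oxygen cleavage, and should leave the doubly ortho-substituted secondary aroyl esters, the MOM and TBS groups and the elimination-prone β-aroyloxy ester untouched.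

Step 12
Reactants: 14 (acyclic bis-iodo diacid)
Product: 16 (3R,4S)-4-{[(3R,4S)-4-[(tert-butyldimethylsilyl)oxy]-7-methoxy-8-(methoxymethoxy)-3-methyl-1-oxoisochroman-6-yl]oxy}-7-methoxy-6,8-bis(methoxymethoxy)-3-methylisochroman-1-one, via mono-lactone iodo acid 15 (not isolated)
Conditions: Cs2CO3, Ni(cod)2 (2.2 equiv), dtbbpy, DMF (0.005 M), rt; then Ir[dF(CF3)ppy]2(dtbbpy)PF6 (2 mol%), blue LEDs (450 nm), 25 °C
Reagents that add atoms: none
Why: Proposed new method: twofold intramolecular decarboxylative arylation, in which zerovalent nickel inserts into both C–I bonds to give two aryl iodide complexes of divalent nickel, each caesium carboxylate can bind the nickel centre of its own half and is oxidised by the photoexcited iridium complex, loss of CO2 leaves a planar α-oxy radical at C4 (α-aryloxy) or C4′ (α-silyloxy) that is captured by that nickel centre, and C(sp2)–C(sp3) reductive elimination from the trivalent nickel aryl alkyl forms C4a–C4 and C4a′–C4′; the closest known reaction type is the intermolecular nickel/photoredox decarboxylative arylation of α-oxy and α-amino acids with aryl halides, which has not been used to close a lactone ring. Each δ-lactone is closed as a six-membered ring by reductive elimination from a seven-membered nickelacycle in which the aroyl ester has turned into its s-cis conformer, and the two closures are independent (15 shows the lower ring closed first; the order is immaterial). The new stereocentres C4 and C4′ are set by 1,2-induction from the methyl-bearing centres C3 and C3′: the radical erases the C2 configuration of each acid, capture at nickel is reversible, and reductive elimination through a half-chair that places the C4 oxygen substituent trans to the C3 methyl group is expected to be favoured, trans also being the more stable arrangement of 3,4-disubstituted 3,4-dihydroisocoumarins. The step needs 3,4-trans selectivity in both rings and ring closure in preference to intermolecular coupling, hydrogen abstraction or protodeiodination; nickel placed stoichiometrically on both arenes beforehand, the carboxylate-to-nickel chelate, high dilution and the 1,6-relationship of C4 and C4a within each half should secure the ring closure, and crossed closure is impossible because C4 is attached through oxygen to a position meta to the lower C–I bond. All phenols are MOM ethers, so the two α-oxy carboxylates are the only groups the photocatalyst can oxidise.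

Step 13
Reactants: 16 (protected bis-lactone)
Product: 17 (3R,4S)-6,8-dihydroxy-4-{[(3R,4S)-4,8-dihydroxy-7-methoxy-3-methyl-1-oxoisochroman-6-yl]oxy}-7-methoxy-3-methylisochroman-1-one
Conditions: HCl (1 M), MeOH/THF (1:1), 35 °C
Reagents that add atoms: none
Why: Acid-catalysed acetal cleavage (three aryl MOM groups) and desilylation in one operation; the conditions should be too mild to ionise the C4 aryl ether, whose benzylic cation is destabilised by the ortho lactone carbonyl and the β-acyloxy group, and no base is present that could rearrange the 4′-hydroxy lactone to a phthalide.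

**Compound list**
1 | 2-methoxybenzene-1,3-diol (2-methoxyresorcinol) | COc1c(O)cccc1O | starting material
2 | 2-methoxy-1,3-bis(methoxymethoxy)benzene | COCOc1cccc(OCOC)c1OC | intermediate
3 | 2-[4-methoxy-3,5-bis(methoxymethoxy)phenyl]-4,4,5,5-tetramethyl-1,3,2-dioxaborolane | COCOc1cc(cc(OCOC)c1OC)B1OC(C)(C)C(C)(C)O1 | intermediate
4 | 5-iodo-2-methoxy-1,3-bis(methoxymethoxy)benzene | Ic1cc(OCOC)c(OC)c(OCOC)c1 | intermediate
5 | 6-iodo-3-methoxy-2,4-bis(methoxymethoxy)benzoic acid | Ic1cc(OCOC)c(OC)c(OCOC)c1C(=O)O | intermediate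
6 | D-threonine, (2R,3S)-2-amino-3-hydroxybutanoic acid | C[C@H](O)[C@@H](N)C(=O)O | starting material
7 | (2R,3S)-2,3-dihydroxybutanoic acid | C[C@H](O)[C@@H](O)C(=O)O | intermediate
8 | methyl (2R,3S)-2,3-dihydroxybutanoate | C[C@H](O)[C@@H](O)C(=O)OC | intermediate
9 | methyl (2R,3R)-2-hydroxy-3-{[6-iodo-3-methoxy-2,4-bis(methoxymethoxy)benzoyl]oxy}butanoate | Ic1cc(OCOC)c(OC)c(OCOC)c1C(=O)O[C@H](C)[C@@H](O)C(=O)OC | intermediate
10 | methyl (2R,3R)-2-[(tert-butyldimethylsilyl)oxy]-3-{[6-iodo-3-methoxy-2,4-bis(methoxymethoxy)benzoyl]oxy}butanoate | Ic1cc(OCOC)c(OC)c(OCOC)c1C(=O)O[C@H](C)[C@@H](O[Si](C)(C)C(C)(C)C)C(=O)OC | intermediate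
11 | methyl (2R,3R)-2-[(tert-butyldimethylsilyl)oxy]-3-[(2,4-dihydroxy-6-iodo-3-methoxybenzoyl)oxy]butanoate | Ic1cc(O)c(OC)c(O)c1C(=O)O[C@H](C)[C@@H](O[Si](C)(C)C(C)(C)C)C(=O)OC | intermediate
12 | methyl (2S,3R)-2-[3-hydroxy-5-iodo-2-methoxy-4-({[(2R,3R)-3-[(tert-butyldimethylsilyl)oxy]-4-methoxy-4-oxobutan-2-yl]oxy}carbonyl)phenoxy]-3-{[6-iodo-3-methoxy-2,4-bis(methoxymethoxy)benzoyl]oxy}butanoate | Ic1cc(OCOC)c(OC)c(OCOC)c1C(=O)O[C@H](C)[C@H](Oc1cc(c(C(=O)O[C@H](C)[C@@H](O[Si](C)(C)C(C)(C)C)C(=O)OC)c(O)c1OC)I)C(=O)OC | intermediate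
13 | methyl (2S,3R)-2-[5-iodo-2-methoxy-3-(methoxymethoxy)-4-({[(2R,3R)-3-[(tert-butyldimethylsilyl)oxy]-4-methoxy-4-oxobutan-2-yl]oxy}carbonyl)phenoxy]-3-{[6-iodo-3-methoxy-2,4-bis(methoxymethoxy)benzoyl]oxy}butanoate | Ic1cc(OCOC)c(OC)c(OCOC)c1C(=O)O[C@H](C)[C@H](Oc1cc(c(C(=O)O[C@H](C)[C@@H](O[Si](C)(C)C(C)(C)C)C(=O)OC)c(OCOC)c1OC)I)C(=O)OC | intermediate
14 | (2S,3R)-2-[4-({[(1R,2R)-1-carboxy-1-[(tert-butyldimethylsilyl)oxy]propan-2-yl]oxy}carbonyl)-5-iodo-2-methoxy-3-(methoxymethoxy)phenoxy]-3-{[6-iodo-3-methoxy-2,4-bis(methoxymethoxy)benzoyl]oxy}butanoic acid | Ic1cc(OCOC)c(OC)c(OCOC)c1C(=O)O[C@H](C)[C@H](Oc1cc(c(C(=O)O[C@H](C)[C@@H](O[Si](C)(C)C(C)(C)C)C(=O)O)c(OCOC)c1OC)I)C(=O)O | intermediate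
15 | (2S,3R)-2-{[(3R,4S)-4-[(tert-butyldimethylsilyl)oxy]-7-methoxy-8-(methoxymethoxy)-3-methyl-1-oxoisochroman-6-yl]oxy}-3-{[6-iodo-3-methoxy-2,4-bis(methoxymethoxy)benzoyl]oxy}butanoic acid | Ic1cc(OCOC)c(OC)c(OCOC)c1C(=O)O[C@H](C)[C@H](Oc1cc2c(c(OCOC)c1OC)C(=O)O[C@H](C)[C@H]2O[Si](C)(C)C(C)(C)C)C(=O)O | intermediate
16 | (3R,4S)-4-{[(3R,4S)-4-[(tert-butyldimethylsilyl)oxy]-7-methoxy-8-(methoxymethoxy)-3-methyl-1-oxoisochroman-6-yl]oxy}-7-methoxy-6,8-bis(methoxymethoxy)-3-methylisochroman-1-one | COc1c(OCOC)cc2c(c1OCOC)C(=O)O[C@H](C)[C@H]2Oc1cc2c(c(OCOC)c1OC)C(=O)O[C@H](C)[C@H]2O[Si](C)(C)C(C)(C)C | intermediate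
17 | (3R,4S)-6,8-dihydroxy-4-{[(3R,4S)-4,8-dihydroxy-7-methoxy-3-methyl-1-oxoisochroman-6-yl]oxy}-7-methoxy-3-methylisochroman-1-one | COc1c(O)cc2c(c1O)C(=O)O[C@H](C)[C@H]2Oc1cc2c(c(O)c1OC)C(=O)O[C@H](C)[C@H]2O | target

**Step count and risks**

Total step count: 13. Longest linear sequence: 11 steps (1, 2, 3, 6, 7, 8, 9, 10, 11, 12, 13, from 2-methoxyresorcinol).

Steps most likely to fail:

1. Step 12 (Proposed new method). The α-oxy radicals may decay before ring closure: the aroyl ester has to rotate into its s-cis conformer, so hydrogen abstraction, intermolecular coupling to oligomers or light-induced loss of the aryl group from nickel (protodeiodination) can compete. The 1,2-induction may also give too little trans selectivity in one of the two rings. The fallback uses known chemistry, forms the same aryl–C4 bonds by a long-lived aryl-metal species, and makes the ether afterwards; it sets out from 5 and returns to the route at 16. Acid 5 is esterified with commercial (S)-but-3-en-2-ol, C[C@H](O)C=C, under Mitsunobu conditions (inversion) to (R)-but-3-en-2-yl 6-iodo-3-methoxy-2,4-bis(methoxymethoxy)benzoate F1. Ozonolysis (O3, CH2Cl2, −78 °C; Me2S) should give the α-acyloxy aldehyde F2. Nozaki–Hiyama–Kishi ring closure (CrCl2, NiCl2 cat., DMF, rt) adds the aryl species of trivalent chromium to the aldehyde and should give the 4-hydroxy lactone as its (4S)-epimer F3 and its (4R)-epimer F4, which are separated; both are used. F3 is silylated (TBSCl, imidazole) to the silyl ether F5, whose MOM groups are removed (ZnBr2, n-PrSH) to give the 6,8-diol F6. Mitsunobu etherification of the (4R)-alcohol F4 with the 6-hydroxyl of F6 (inversion at C4, the 8-hydroxyl being chelated) should give the ether-linked bis-lactone F7, and MOM protection of its 8′-hydroxyl (MOMCl, i-Pr2NEt) gives 16.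

2. Step 6. The oxyphosphonium ion may form at the wrong hydroxyl, or the β-oxyphosphonium ion may collapse by intramolecular displacement to the glycidic ester, or eliminate, before the hindered carboxylate attacks. The fallback fixes the regiochemistry with a protecting group; it sets out from 8 and returns at 10. Diol 8 is silylated at the more acidic α-hydroxyl (TBSCl, imidazole, DMF, 0 °C) to methyl (2R,3S)-2-[(tert-butyldimethylsilyl)oxy]-3-hydroxybutanoate F8. Mitsunobu esterification of its only free hydroxyl with 5 (inversion at C3) gives 10 directly, and the 9 needed for step 9 is then obtained by desilylating part of 10 with HF·pyridine in THF.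

3. Step 9. Displacement at the α-carbon next to the bulky β-aroyloxy group may be slow, so that the betaine is consumed by side reactions (alkylation of the hydrazide, elimination) or the chelated ortho-phenol also reacts. The fallback replaces in-situ activation by a preformed sulfonate and a phenoxide; it sets out from 9 and returns at 12. Alcohol 9 is converted (Tf2O, 2,6-lutidine, CH2Cl2, −78 °C) into methyl (2R,3R)-3-{[6-iodo-3-methoxy-2,4-bis(methoxymethoxy)benzoyl]oxy}-2-{[(trifluoromethyl)sulfonyl]oxy}butanoate F9. This is displaced with inversion by the mono-potassium para-phenoxide of 11 (K2CO3, 1 equiv, MeCN, −20 °C to rt) to give 12.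

**Further compounds**
F1 | step 12 | (R)-but-3-en-2-yl 6-iodo-3-methoxy-2,4-bis(methoxymethoxy)benzoate | Ic1cc(OCOC)c(OC)c(OCOC)c1C(=O)O[C@H](C)C=C
F2 | step 12 | (R)-1-oxopropan-2-yl 6-iodo-3-methoxy-2,4-bis(methoxymethoxy)benzoate | Ic1cc(OCOC)c(OC)c(OCOC)c1C(=O)O[C@H](C)C=O
F3 | step 12 | (3R,4S)-4-hydroxy-7-methoxy-6,8-bis(methoxymethoxy)-3-methylisochroman-1-one | COc1c(OCOC)cc2c(c1OCOC)C(=O)O[C@H](C)[C@H]2O
F4 | step 12 | (3R,4R)-4-hydroxy-7-methoxy-6,8-bis(methoxymethoxy)-3-methylisochroman-1-one | COc1c(OCOC)cc2c(c1OCOC)C(=O)O[C@H](C)[C@@H]2O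
F5 | step 12 | (3R,4S)-4-[(tert-butyldimethylsilyl)oxy]-7-methoxy-6,8-bis(methoxymethoxy)-3-methylisochroman-1-one | COc1c(OCOC)cc2c(c1OCOC)C(=O)O[C@H](C)[C@H]2O[Si](C)(C)C(C)(C)C
F6 | step 12 | (3R,4S)-4-[(tert-butyldimethylsilyl)oxy]-6,8-dihydroxy-7-methoxy-3-methylisochroman-1-one | COc1c(O)cc2c(c1O)C(=O)O[C@H](C)[C@H]2O[Si](C)(C)C(C)(C)C
F7 | step 12 | (3R,4S)-4-{[(3R,4S)-4-[(tert-butyldimethylsilyl)oxy]-8-hydroxy-7-methoxy-3-methyl-1-oxoisochroman-6-yl]oxy}-7-methoxy-6,8-bis(methoxymethoxy)-3-methylisochroman-1-one | COc1c(OCOC)cc2c(c1OCOC)C(=O)O[C@H](C)[C@H]2Oc1cc2c(c(O)c1OC)C(=O)O[C@H](C)[C@H]2O[Si](C)(C)C(C)(C)C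
F8 | step 6 | methyl (2R,3S)-2-[(tert-butyldimethylsilyl)oxy]-3-hydroxybutanoate | C[C@H](O)[C@@H](O[Si](C)(C)C(C)(C)C)C(=O)OC
F9 | step 9 | methyl (2R,3R)-3-{[6-iodo-3-methoxy-2,4-bis(methoxymethoxy)benzoyl]oxy}-2-{[(trifluoromethyl)sulfonyl]oxy}butanoate | Ic1cc(OCOC)c(OC)c(OCOC)c1C(=O)O[C@H](C)[C@@H](OS(=O)(=O)C(F)(F)F)C(=O)OC
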